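The numbers in the tables were generated by integration on assumed constants; the scatter is artificial.

If a triple product holds 3 units of reagent, then 3.00 is the crossing charge, the reagent per solid substrate at which the reagent charged just fills the solid substrate charged. Below the crossing, reagent is the limiting reagent, and the triple product can reach at most the charge divided by the crossing. Above it, the solid substrate is the limit.

| flask | solid substrate | reagent | remark | time |
|---|---|---|---|---|
| Tuesday's | 6.7 mM | 1 equiv | run made earlier |  |
| Friday's | 5 mM | 1 equiv | run made earlier |  |
| grey | 10 mM | 1.00 equiv |  | 15 min |
| blue | 10 mM | 2.00 equiv |  | 15 min |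
| amber | 10 mM | 4.00 equiv |  | 15 min |

- Tuesday's (time / min: triple product / %, mono adduct / %): 0.250: 2.3, 6.0; 0.833: 16.6, 9.4; 1.33: 22.1, 8.3; 2.00: 22.2, 3.4; 3.00: 22.4, 0
- Friday's (time / min: triple product / %, mono adduct / %): 0.667: 12.3, 13.5; 1.33: 18.7, 10.5; 2.00: 19.6, 4.5; 2.50: 19.8, 3.6; 3.00: 19.0, 1.3

(each reading ± 0.5 percentage points)

- solid, in amounts per volume of the solution: solid substrate
- the earlier runs were read with a standard deviation of 0.5 percentage points
- at the start none of the solid substrate is in solution

- how much triple product is there at the end, in percent of the solid substrate charged: for each flask in turn (grey, blue, amber)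

Both earlier runs lie below the crossing, with a ceiling of 33.3 %. Yet the triple product levelled near 22.4 % on Tuesday and near 19.6 % on Friday. On Tuesday the mono adduct went on fading, from 8.3 % to 0 %, while the triple product stayed level, so some material was leaving by another road.

Two colleagues read this differently. The first holds to the crossing: the shortfall belongs to flasks short of reagent. Grey and blue stay under 33.3 % and 66.7 %, but amber, at 4.00 equiv, stands above the crossing and should come close to 100 %. That is also my own reckoning.

The second colleague made the forecast and expects a loss at every charge, because, in the forecast's words, “Mono then partitions between further reagent attack and loss”. The forecast gives 25 %, 55 % and 87 %.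

The flasks give 26.1 %, 59.4 % and 99.1 %. Amber therefore goes to the first colleague, 12 percentage points above the forecast. The forecast keeps the region below the crossing, where it lies nearer than the ceiling: in grey it is off by 1.1 points against 7.2 points, and in blue by 4.4 points against 7.3 points. Side product, which counts as two in its percentage, ends at 27.1 % in blue and 0.948 % in amber.

    starting material + mono adduct → side product (k = 15.0 M⁻¹ s⁻¹)
    reagent + mono adduct → bis adduct (k = 22.0 M⁻¹ s⁻¹)
    2 starting material → self-condensation product (k = 0.00240 M⁻¹ s⁻¹)
    starting material + reagent → mono adduct (k = 25.0 M⁻¹ s⁻¹)
    reagent + bis adduct → triple product (k = 32.0 M⁻¹ s⁻¹)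
    solid substrate ⇌ starting material, rate k6*(cs6 - [starting material]) while solid is left; crystals form when [starting material] > cs6 (solubility = 3.20 mM, k = 0.0280 s⁻¹)

Measured against the crossing, the triple product in amber holds 74.3 % of the charged reagent, and 26 % of that charge stands unbound at the end.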